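The numbers in the tables were generated by integration with constants of no real substance; the scatter is artificial.

Watch the first minutes: in Friday's, Saturday's and Tuesday's runs the trapped intermediate climbs quickly, then flattens, and their last readings are 29.6%, 30.4% and 30.2%.

| flask | starting material | partner | capture agent | remark | time |
|---|---|---|---|---|---|
| Friday's | 0.30 M | 1 equiv | 0.090 M | run made earlier |  |
| Saturday's | 0.30 M | 0.67 equiv | 0.090 M | run made earlier |  |
| Tuesday's | 0.30 M | 1.5 equiv | 0.090 M | run made earlier |  |
| autumn | 0.30 M (fed, over 10 min) | 1.00 equiv | 0.0900 M | all else is in the flask from the start; the feed brings no volume worth counting | 12 min |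
| winter | 0.30 M | 1.00 equiv (fed, over 10 min) | 0.0900 M | all else is in the flask from the start; the feed brings no volume worth counting | 12 min |
| noon | 0.30 M | 1.00 equiv | 0.0900 M | everything together at the start | 12 min |

| run | time / min | trapped intermediate / % | target / % |
|---|---|---|---|
| Friday's | 1.50 | 24.3 | 1.0 |
| Friday's | 3.00 | 29.3 | 2.3 |
| Friday's | 5.00 | 30.5 | 3.1 |
| Friday's | 6.00 | 30.6 | 4.0 |
| Friday's | 8.00 | 28.8 | 5.0 |
| Friday's | 10.0 | 29.2 | 5.5 |
| Friday's | 12.0 | 29.6 | 7.5 |
| Saturday's | 0.833 | 20.0 | 1.3 |
| Saturday's | 1.33 | 24.5 | 1.5 |
| Saturday's | 2.00 | 28.9 | 1.1 |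
| Saturday's | 2.50 | 28.6 | 2.2 |
| Saturday's | 4.00 | 29.1 | 2.5 |
| Saturday's | 6.00 | 30.2 | 4.1 |
| Saturday's | 10.0 | 30.4 | 4.9 |
| Tuesday's | 0.500 | 11.4 | 1.8 |
| Tuesday's | 1.33 | 22.2 | 2.3 |
| Tuesday's | 2.50 | 27.1 | 3.9 |
| Tuesday's | 4.00 | 30.5 | 3.3 |
| Tuesday's | 6.00 | 30.7 | 5.4 |
| Tuesday's | 8.00 | 29.3 | 6.4 |
| Tuesday's | 10.0 | 30.2 | 7.7 |

(standard deviation of a reading: 0.5 percentage points)



- the flask with the highest amount of trapped intermediate, in percent of the starting material charged ("all alike" if they lie within 1.5 percentage points) (autumn / winter / noon / all alike)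
- final trapped intermediate, as a percentage of the starting material charged, in autumn
- final trapped intermediate, as a percentage of the starting material charged, in winter
- final trapped intermediate, as a percentage of the starting material charged, in noon

Bound the answer from above first. Capture agent is the limiting reagent here, charged at 0.0900 M against 0.30 M of starting material. Taking one capture agent per trapped intermediate, define the ceiling as capture agent charged divided by starting material charged: 30.0%.

Then reckon just the shortfall below the ceiling; this reckoning is my own. Read against the ceiling, Tuesday's first reading gives a climb of 0.956 min⁻¹, slower than Friday's 1.11 min⁻¹, so use it as the cautious rate. Autumn is the hard case, because its starting material enters over 10 min: if the climb follows what has been fed, autumn gets the equivalent of 7.00 min with the full charge, less than noon's 12 min. On that assumption the shortfall in autumn is 0.037 percentage points, an estimate that puts the lower end of my bracket at 29.96%.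

The forecast says all alike, with 29.7% for autumn, 30% for winter and 30% for noon, calling the plateau “exactly the capture agent's ceiling”. Its winter and noon figures stand at the ceiling. Its autumn figure lies below the lower end of my bracket by 0.26 points, less than the scatter of 0.5 points.

The flasks give 30.0% in autumn, 30.0% in winter and 30.0% at noon, so the verdict is all alike.

    2 partner → homo dimer (k = 0.0190 L mol⁻¹ s⁻¹)
    partner + intermediate A ⇌ intermediate B (K = 7.60 L mol⁻¹, k = 0.160 L mol⁻¹ s⁻¹)
    capture agent + intermediate A → trapped intermediate (k = 0.160 L mol⁻¹ s⁻¹)
    starting material → intermediate A (k = 0.0830 s⁻¹)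
    partner + intermediate A → target (k = 0.00300 L mol⁻¹ s⁻¹)

Autumn still holds 0.0073% of its own capture agent at 12.0 min. The forecast's 30% for winter belongs to a charge of 0.0900 M of capture agent, so weigh that charge with care. Raise it in winter to 0.15 M, with the rest held, and the ceiling becomes 50.0%; that flask ends at 50.0%.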